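**Retrosynthetic overview**
1. Last bond: C3 of the left butenolide ring (O1–C2(=O)–C3=C3a–C7a) to the adjacent CH2 of the two-carbon bridge. It is made from enol lactone 8 (left half, C3 still CH2, double bond at C3a=C7a) and aldehyde 22 (right half, bridge present as CH2–CHO) by a one-pot condensation, hydride transfer and tautomerisation.
2. Enabling feature: the left lactone ring is the C7a-protonated tautomer of an aromatic 2-hydroxyfuran. In the deconjugated isomer 8 the C3 methylene is a CH-acid between C2=O and the C3a=C7a enol bond; the ylidene formed at C3 accepts hydride because the adduct is aromatic, and reprotonation at C7a sets that centre thermodynamically (lactone oxygen equatorial).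
3. The two 1-methyl-1-vinyl-2-isopropenylcyclohexane rings have opposite absolute configuration, so each comes from one enantiomer of verbenone: vinyl cuprate addition anti to the gem-dimethyl bridge, then Lewis-acid fragmentation of the cyclobutane (a temporary ring absent from the target), which releases the isopropenyl group and a regiodefined enol acetate.
4. Ring order, left: cyclohexane (from the pinane) → enol lactone (step 5) → butenolide (step 13). Right: cyclohexane → cis-fused γ-lactone by equatorial hydride delivery (step 9) → α-methylene lactone → C3 side chain and C3 stereocentre by a formyl-equivalent Giese addition (step 11).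

Key step: step 13

Remark: (1R,5R)-(+)-verbenone is taken as a catalogue compound like its (1S,5S)-(−) enantiomer (it is otherwise one allylic oxidation from (+)-α-pinene); lactone locants follow 1-benzofuran numbering (O1, C2 carbonyl, C3, C3a, C4–C7, C7a).

**Left half**

Step 1
Reactants: 1 (1S,5S)-(−)-verbenone
Product: 2 (1S,4R,5R)-4-ethenyl-4,6,6-trimethylbicyclo[3.1.1]heptan-2-one
Conditions: CH2=CHMgBr (1.5 equiv), CuBr·SMe2 (10 mol%), THF, −40 → 0 °C; sat. aq NH4Cl
Reagents that add atoms: vinylmagnesium bromide, C=C[Mg]Br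
Why: Copper-catalysed conjugate addition of a vinyl Grignard reagent to the β-methyl enone; the cuprate should attack C4 from the face opposite the gem-dimethyl bridge, so vinyl ends up anti and methyl syn to C6, the later isopropenyl carbon.

Step 2
Reactants: 2 (1S,4R,5R)-4-ethenyl-4,6,6-trimethylbicyclo[3.1.1]heptan-2-one
Product: 3 (4R,5R)-5-ethenyl-5-methyl-4-(prop-1-en-2-yl)cyclohex-1-en-1-yl acetate
Conditions: BF3·OEt2 (2 equiv), Zn(OAc)2 (2 equiv), Ac2O, 0 → 25 °C
Reagents that add atoms: acetic anhydride, CC(=O)OC(C)=O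
Why: Lewis-acid-mediated cyclobutane ring opening of a pinan-2-one (heterolysis of the C1–C6 bond α to the carbonyl) should give an enolate trapped as the enol acetate and a tertiary cation that loses a methyl proton (E1) to the isopropenyl group; the two stereocentres are untouched and the enol double bond sits on the former bridgehead carbon.

Step 3
Reactants: 3 (4R,5R)-5-ethenyl-5-methyl-4-(prop-1-en-2-yl)cyclohex-1-en-1-yl acetate
Product: 6 ethyl 2-[(1S,4R,5R)-4-ethenyl-4-methyl-2-oxo-5-(prop-1-en-2-yl)cyclohexyl]acetate, via lithium enolate 4 (not isolated), via axial C-1 epimer 5 (not isolated)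
Conditions: MeLi (2.05 equiv), THF, 0 °C; BrCH2CO2Et (1.3 equiv), DMPU, −78 → 0 °C; then NaOEt (0.1 equiv), EtOH, 25 °C; aqueous work-up
Reagents that add atoms: ethyl bromoacetate, CCOC(=O)CBr
Why: Cleavage of the enol acetate with methyllithium gives a regiodefined lithium enolate that is alkylated (SN2 enolate alkylation) at the former bridgehead carbon; axial attack should give the axial ester first and ethoxide equilibration should place CH2CO2Et equatorial (in this series the centre becomes sp2 in step 5).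

Step 4
Reactants: 6 ethyl 2-[(1S,4R,5R)-4-ethenyl-4-methyl-2-oxo-5-(prop-1-en-2-yl)cyclohexyl]acetate
Product: 7 2-[(1S,4R,5R)-4-ethenyl-4-methyl-2-oxo-5-(prop-1-en-2-yl)cyclohexyl]acetic acid
Conditions: LiOH·H2O (3 equiv), THF/H2O 3:1, 25 °C; then 1 M HCl to pH 3
Reagents that add atoms: lithium hydroxide, [Li+].[OH-]
Why: Ester saponification; no other group in the molecule is sensitive to aqueous hydroxide.

Step 5
Reactants: 7 2-[(1S,4R,5R)-4-ethenyl-4-methyl-2-oxo-5-(prop-1-en-2-yl)cyclohexyl]acetic acid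
Product: 8 (5R,6R)-6-ethenyl-6-methyl-5-(prop-1-en-2-yl)-4,5,6,7-tetrahydro-1-benzofuran-2(3H)-one
Conditions: Ac2O, NaOAc (0.5 equiv), 100 °C
Reagents that add atoms: none
Why: Dehydrative enol lactonisation of a γ-keto acid through its mixed anhydride (the classical route to Δβ,γ-butenolides); the tetrasubstituted C3a=C7a enol double bond should be favoured over the C7=C7a isomer.

**Right half**

Step 6
Reactants: 9 (1R,5R)-(+)-verbenone
Product: 10 (1R,4S,5S)-4-ethenyl-4,6,6-trimethylbicyclo[3.1.1]heptan-2-one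
Conditions: CH2=CHMgBr (1.5 equiv), CuBr·SMe2 (10 mol%), THF, −40 → 0 °C; sat. aq NH4Cl
Reagents that add atoms: vinylmagnesium bromide, C=C[Mg]Br
Why: Copper-catalysed conjugate addition as in step 1, with attack anti to the gem-dimethyl bridge setting the quaternary centre in the mirror-image sense.

Step 7
Reactants: 10 (1R,4S,5S)-4-ethenyl-4,6,6-trimethylbicyclo[3.1.1]heptan-2-one
Product: 11 (4S,5S)-5-ethenyl-5-methyl-4-(prop-1-en-2-yl)cyclohex-1-en-1-yl acetate
Conditions: BF3·OEt2 (2 equiv), Zn(OAc)2 (2 equiv), Ac2O, 0 → 25 °C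
Reagents that add atoms: acetic anhydride, CC(=O)OC(C)=O
Why: Lewis-acid-mediated cyclobutane ring opening as in step 2, giving the isopropenyl group and the regiodefined enol acetate without touching the two stereocentres.

Step 8
Reactants: 11 (4S,5S)-5-ethenyl-5-methyl-4-(prop-1-en-2-yl)cyclohex-1-en-1-yl acetate
Product: 14 ethyl 2-[(1R,4S,5S)-4-ethenyl-4-methyl-2-oxo-5-(prop-1-en-2-yl)cyclohexyl]acetate, via lithium enolate 12 (not isolated), via axial C-1 epimer 13 (not isolated)
Conditions: MeLi (2.05 equiv), THF, 0 °C; BrCH2CO2Et (1.3 equiv), DMPU, −78 → 0 °C; then NaOEt (0.1 equiv), EtOH, 25 °C; aqueous work-up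
Reagents that add atoms: ethyl bromoacetate, CCOC(=O)CBr
Why: Regiodefined enolate alkylation as in step 3; the ethoxide equilibration should deliver the all-equatorial ketone (only the 4-methyl axial), which is the C-1 configuration the right half needs (cis to isopropenyl).

Step 9
Reactants: 14 ethyl 2-[(1R,4S,5S)-4-ethenyl-4-methyl-2-oxo-5-(prop-1-en-2-yl)cyclohexyl]acetate
Product: 16 (3aR,5S,6S,7aR)-6-ethenyl-6-methyl-5-(prop-1-en-2-yl)hexahydro-1-benzofuran-2(3H)-one, via hydroxy ester 15 (not isolated)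
Conditions: L-Selectride (1.2 equiv), THF, −78 → 0 °C; then 1 M HCl, 25 °C
Reagents that add atoms: none
Why: Bulky trialkylborohydride reduction; the axial 4-methyl group blocks the axial trajectory, so hydride should enter equatorially and give the axial alcohol cis to the equatorial side chain, which closes to the cis-fused γ-lactone (lactonisation).

Step 10
Reactants: 16 (3aR,5S,6S,7aR)-6-ethenyl-6-methyl-5-(prop-1-en-2-yl)hexahydro-1-benzofuran-2(3H)-one
Product: 20 (3aR,5S,6S,7aR)-6-ethenyl-6-methyl-3-methylidene-5-(prop-1-en-2-yl)hexahydro-1-benzofuran-2(3H)-one, via lactone lithium enolate 17 (not isolated), via Mannich base 18 (not isolated), via trimethylammonium iodide 19 (not isolated)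
Conditions: LDA (1.1 equiv), THF, −78 °C; CH2=NMe2+ I− (1.5 equiv), −78 → 25 °C; then MeI (5 equiv), MeOH, 25 °C; then sat. aq NaHCO3, CH2Cl2, 25 °C
Reagents that add atoms: Eschenmoser's salt, C=[N+](C)C.[I-]
Why: Eschenmoser α-methylenation (Mannich reaction of the lactone enolate, N-quaternisation, Hofmann-type elimination); the C3 centre formed in the Mannich step is removed again by the elimination.

Step 11
Reactants: 20 (3aR,5S,6S,7aR)-6-ethenyl-6-methyl-3-methylidene-5-(prop-1-en-2-yl)hexahydro-1-benzofuran-2(3H)-one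
Product: 21 (3S,3aR,5S,6S,7aR)-3-[(1,3-dioxolan-2-yl)methyl]-6-ethenyl-6-methyl-5-(prop-1-en-2-yl)hexahydro-1-benzofuran-2(3H)-one
Conditions: 1,3-dioxolane/MeCN 1:1, (n-Bu4N)4W10O32 (2 mol%), 390 nm LED, 25 °C
Reagents that add atoms: 1,3-dioxolane, C1COCO1
Why: Decatungstate hydrogen-atom-transfer photocatalysis followed by Giese addition; the nucleophilic dioxolan-2-yl radical should add only to the electron-poor exocyclic methylene, and hydrogen return from the bulky reduced polyoxotungstate to the planar C3 radical should come from the convex face (syn to H-3a and H-7a), placing the side chain on the concave face (3S).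

Step 12
Reactants: 21 (3S,3aR,5S,6S,7aR)-3-[(1,3-dioxolan-2-yl)methyl]-6-ethenyl-6-methyl-5-(prop-1-en-2-yl)hexahydro-1-benzofuran-2(3H)-one
Product: 22 2-[(3S,3aR,5S,6S,7aR)-6-ethenyl-6-methyl-2-oxo-5-(prop-1-en-2-yl)octahydro-1-benzofuran-3-yl]acetaldehyde
Conditions: 2 M aq HCl/THF 1:2, 25–40 °C
Reagents that add atoms: water, O
Why: Acid-catalysed acetal hydrolysis; the lactone α-centre is β to the new aldehyde and is not enolised under these conditions.

**Fragment union**

Step 13
Reactants: 8 (5R,6R)-6-ethenyl-6-methyl-5-(prop-1-en-2-yl)-4,5,6,7-tetrahydro-1-benzofuran-2(3H)-one; 22 2-[(3S,3aR,5S,6S,7aR)-6-ethenyl-6-methyl-2-oxo-5-(prop-1-en-2-yl)octahydro-1-benzofuran-3-yl]acetaldehyde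
Product: 25 (5R,6R,7aR)-6-ethenyl-3-{2-[(3S,3aR,5S,6S,7aR)-6-ethenyl-6-methyl-2-oxo-5-(prop-1-en-2-yl)octahydro-1-benzofuran-3-yl]ethyl}-6-methyl-5-(prop-1-en-2-yl)-5,6,7,7a-tetrahydro-1-benzofuran-2(4H)-one (target CNP0332736.1), via 3-ylidene enol lactone 23 (not isolated), via 2-hydroxyfuran 24 (not isolated)
Conditions: 8 (1.2 equiv), 22 (1.0 equiv), L-proline (20 mol%), diethyl 2,6-dimethyl-1,4-dihydropyridine-3,5-dicarboxylate (Hantzsch ester, 1.3 equiv), CH2Cl2, 25 → 40 °C; then DBU (0.3 equiv), 25 °C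
Reagents that add atoms: none
Why: Proposed new method: amine-catalysed Knoevenagel-type condensation of the CH-acidic C3 methylene of 8 (activated by C2=O and the C3a=C7a enol double bond) with aldehyde 22 should give ylidene 23, whose exocyclic carbon accepts hydride from the Hantzsch ester because the adduct is the aromatic 2-hydroxyfuran 24, which then tautomerises by protonation at C7a to the conjugated butenolide. The closest known reactions are the organocatalytic three-component reductive alkylation of cyclic CH-acids (aldehyde, Hantzsch ester, proline), the condensation of 2(3H)-furanones with aldehydes to 3-ylidene derivatives, and the base-promoted 2(3H)- to 2(5H)-furanone isomerisation. No ring is closed; the step forms the C3–CH2 bond, adjusts the oxidation level and moves the double bond to C3=C3a. The only new stereocentre, C7a, is set under thermodynamic control during the DBU equilibration through the furanolate: the 7aR epimer keeps the lactone oxygen equatorial on the chair with axial 6-methyl and equatorial vinyl and isopropenyl groups, whereas the epimer needs the flipped chair; the C3–H of the saturated right lactone is roughly ten pKa units less acidic and should not be touched. Regioselectivity (C3 versus C7a attack on the aldehyde) is secured because only the C3 aldol adduct can dehydrate while the hindered C7a adduct reverts, and chemoselectivity because the Hantzsch ester reduces only the electron-poor ylidene and leaves the four isolated alkenes and both lactones alone.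

**Compound list**

1 | (1S,5S)-(−)-verbenone, (1S,5S)-4,6,6-trimethylbicyclo[3.1.1]hept-3-en-2-one | CC1=CC(=O)[C@H]2C[C@@H]1C2(C)C | starting material
2 | (1S,4R,5R)-4-ethenyl-4,6,6-trimethylbicyclo[3.1.1]heptan-2-one | C[C@]1(C=C)CC(=O)[C@H]2C[C@@H]1C2(C)C | intermediate
3 | (4R,5R)-5-ethenyl-5-methyl-4-(prop-1-en-2-yl)cyclohex-1-en-1-yl acetate | C=C[C@@]1(C)CC(OC(C)=O)=CC[C@@H]1C(=C)C | intermediate
4 | lithium (4R,5R)-5-ethenyl-5-methyl-4-(prop-1-en-2-yl)cyclohex-1-en-1-olate | C=C[C@@]1(C)CC(O[Li])=CC[C@@H]1C(=C)C | intermediate (not isolated)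
5 | ethyl 2-[(1R,4R,5R)-4-ethenyl-4-methyl-2-oxo-5-(prop-1-en-2-yl)cyclohexyl]acetate (axial side chain) | C=C[C@@]1(C)CC(=O)[C@@H](CC(=O)OCC)C[C@@H]1C(=C)C | intermediate (not isolated)
6 | ethyl 2-[(1S,4R,5R)-4-ethenyl-4-methyl-2-oxo-5-(prop-1-en-2-yl)cyclohexyl]acetate | C=C[C@@]1(C)CC(=O)[C@H](CC(=O)OCC)C[C@@H]1C(=C)C | intermediate
7 | 2-[(1S,4R,5R)-4-ethenyl-4-methyl-2-oxo-5-(prop-1-en-2-yl)cyclohexyl]acetic acid | C=C[C@@]1(C)CC(=O)[C@H](CC(=O)O)C[C@@H]1C(=C)C | intermediate
8 | (5R,6R)-6-ethenyl-6-methyl-5-(prop-1-en-2-yl)-4,5,6,7-tetrahydro-1-benzofuran-2(3H)-one | C=C[C@@]1(C)CC2=C(CC(=O)O2)C[C@@H]1C(=C)C | intermediate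
9 | (1R,5R)-(+)-verbenone, (1R,5R)-4,6,6-trimethylbicyclo[3.1.1]hept-3-en-2-one | CC1=CC(=O)[C@@H]2C[C@H]1C2(C)C | starting material
10 | (1R,4S,5S)-4-ethenyl-4,6,6-trimethylbicyclo[3.1.1]heptan-2-one | C[C@@]1(C=C)CC(=O)[C@@H]2C[C@H]1C2(C)C | intermediate
11 | (4S,5S)-5-ethenyl-5-methyl-4-(prop-1-en-2-yl)cyclohex-1-en-1-yl acetate | C=C[C@]1(C)CC(OC(C)=O)=CC[C@H]1C(=C)C | intermediate
12 | lithium (4S,5S)-5-ethenyl-5-methyl-4-(prop-1-en-2-yl)cyclohex-1-en-1-olate | C=C[C@]1(C)CC(O[Li])=CC[C@H]1C(=C)C | intermediate (not isolated)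
13 | ethyl 2-[(1S,4S,5S)-4-ethenyl-4-methyl-2-oxo-5-(prop-1-en-2-yl)cyclohexyl]acetate (axial side chain) | C=C[C@]1(C)CC(=O)[C@H](CC(=O)OCC)C[C@H]1C(=C)C | intermediate (not isolated)
14 | ethyl 2-[(1R,4S,5S)-4-ethenyl-4-methyl-2-oxo-5-(prop-1-en-2-yl)cyclohexyl]acetate | C=C[C@]1(C)CC(=O)[C@@H](CC(=O)OCC)C[C@H]1C(=C)C | intermediate
15 | ethyl 2-[(1R,2R,4S,5S)-4-ethenyl-2-hydroxy-4-methyl-5-(prop-1-en-2-yl)cyclohexyl]acetate | C=C[C@]1(C)C[C@@H](O)[C@@H](CC(=O)OCC)C[C@H]1C(=C)C | intermediate (not isolated)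
16 | (3aR,5S,6S,7aR)-6-ethenyl-6-methyl-5-(prop-1-en-2-yl)hexahydro-1-benzofuran-2(3H)-one (cis-fused) | O=C1O[C@@H]2C[C@@](C)(C=C)[C@H](C(=C)C)C[C@@H]2C1 | intermediate
17 | lithium (3aR,5S,6S,7aR)-6-ethenyl-6-methyl-5-(prop-1-en-2-yl)-3a,4,5,6,7,7a-hexahydro-1-benzofuran-2-olate | [Li]OC1=C[C@H]2C[C@@H](C(=C)C)[C@](C)(C=C)C[C@H]2O1 | intermediate (not isolated)
18 | (3S,3aR,5S,6S,7aR)-3-[(dimethylamino)methyl]-6-ethenyl-6-methyl-5-(prop-1-en-2-yl)hexahydro-1-benzofuran-2(3H)-one (C3 configuration as expected from convex-face attack, inconsequential) | CN(C)C[C@H]1C(=O)O[C@@H]2C[C@@](C)(C=C)[C@H](C(=C)C)C[C@H]12 | intermediate (not isolated)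
19 | 1-[(3S,3aR,5S,6S,7aR)-6-ethenyl-6-methyl-2-oxo-5-(prop-1-en-2-yl)octahydro-1-benzofuran-3-yl]-N,N,N-trimethylmethanaminium iodide | C[N+](C)(C)C[C@H]1C(=O)O[C@@H]2C[C@@](C)(C=C)[C@H](C(=C)C)C[C@H]12.[I-] | intermediate (not isolated)
20 | (3aR,5S,6S,7aR)-6-ethenyl-6-methyl-3-methylidene-5-(prop-1-en-2-yl)hexahydro-1-benzofuran-2(3H)-one | C=C1C(=O)O[C@@H]2C[C@@](C)(C=C)[C@H](C(=C)C)C[C@H]12 | intermediate
21 | (3S,3aR,5S,6S,7aR)-3-[(1,3-dioxolan-2-yl)methyl]-6-ethenyl-6-methyl-5-(prop-1-en-2-yl)hexahydro-1-benzofuran-2(3H)-one | O1CCOC1C[C@@H]2C(=O)O[C@@H]3C[C@@](C)(C=C)[C@H](C(=C)C)C[C@H]23 | intermediate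
22 | 2-[(3S,3aR,5S,6S,7aR)-6-ethenyl-6-methyl-2-oxo-5-(prop-1-en-2-yl)octahydro-1-benzofuran-3-yl]acetaldehyde | O=CC[C@@H]1C(=O)O[C@@H]2C[C@@](C)(C=C)[C@H](C(=C)C)C[C@H]12 | intermediate
23 | (5R,6R)-6-ethenyl-3-{(Z)-2-[(3S,3aR,5S,6S,7aR)-6-ethenyl-6-methyl-2-oxo-5-(prop-1-en-2-yl)octahydro-1-benzofuran-3-yl]ethylidene}-6-methyl-5-(prop-1-en-2-yl)-4,5,6,7-tetrahydro-1-benzofuran-2(3H)-one (alkene geometry drawn as Z, inconsequential) | C=C[C@@]1(C)CC2=C(/C(=C/C[C@@H]3C(=O)O[C@@H]4C[C@@](C)(C=C)[C@H](C(=C)C)C[C@H]34)C(=O)O2)C[C@@H]1C(=C)C | intermediate (not isolated)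
24 | (3S,3aR,5S,6S,7aR)-6-ethenyl-3-{2-[(5R,6R)-6-ethenyl-2-hydroxy-6-methyl-5-(prop-1-en-2-yl)-4,5,6,7-tetrahydro-1-benzofuran-3-yl]ethyl}-6-methyl-5-(prop-1-en-2-yl)hexahydro-1-benzofuran-2(3H)-one | C=C[C@@]1(C)Cc2oc(O)c(CC[C@@H]3C(=O)O[C@@H]4C[C@@](C)(C=C)[C@H](C(=C)C)C[C@H]34)c2C[C@@H]1C(=C)C | intermediate (not isolated)
25 | (5R,6R,7aR)-6-ethenyl-3-{2-[(3S,3aR,5S,6S,7aR)-6-ethenyl-6-methyl-2-oxo-5-(prop-1-en-2-yl)octahydro-1-benzofuran-3-yl]ethyl}-6-methyl-5-(prop-1-en-2-yl)-5,6,7,7a-tetrahydro-1-benzofuran-2(4H)-one | C=C[C@@]1(C)C[C@H]2OC(=O)C(CC[C@@H]3C(=O)O[C@@H]4C[C@@](C)(C=C)[C@H](C(=C)C)C[C@H]34)=C2C[C@@H]1C(=C)C | target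

**Step count and risks**

Total step count: 13. Longest linear sequence: 8 steps (steps 6–13, from 9).

Steps most likely to fail:

1. Step 13 (Proposed new method). Hydride transfer to the singly activated ylidene may be slower than its capture by a second furanolate (Michael bis-adduct) or than prototropic drift of the double bond into the bridge, and the amine catalyst may be acylated by the enol lactone. Fallback (known chemistry, reversed polarity, Pd cross-coupling), setting out from 22 and 8: NaBH4 (MeOH, 0 °C) reduces 22 to the 3-(2-hydroxyethyl) lactone F1; Appel iodination (PPh3, I2, imidazole) gives the 3-(2-iodoethyl) lactone F2; zinc insertion (Zn, LiCl, THF) gives the alkylzinc iodide F3. In parallel, 8 is brominated at C3 through its lithium enolate (LiHMDS, −78 °C; NBS) to the 3-bromo-2(3H)-furanone F4, which triethylamine isomerises to the conjugated 3-bromobutenolide F5 with the equatorial 7a-oxygen. Negishi coupling of F3 with F5 (Pd(dppf)Cl2, THF, 50 °C) forms the same C3–CH2 bond and returns to the route at 25.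

2. Step 2 (the same operation recurs as step 7). The tertiary cation may be captured by acetate, may lose the ring proton to give an isopropylidene group (erasing the adjacent stereocentre), or the alkenes may be acylated by Ac2O/BF3. Fallback (halide-capture opening, then E2), setting out from 2: iodotrimethylsilane (TMSCl, NaI, MeCN, 0 °C) opens the cyclobutane with iodide capture to the tertiary-iodide silyl enol ether F6; DBU (toluene, 60 °C) eliminates HI towards a methyl group to give the isopropenyl silyl enol ether F7; MeLi cleaves the O–Si bond and the route is rejoined at lithium enolate 4. In the mirror-image series, 10 would go the same way through the tertiary-iodide silyl enol ether F8 and the isopropenyl silyl enol ether F9 to lithium enolate 12.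

3. Step 11. Hydrogen return to the C3 radical may show poor facial selectivity, hydrogen abstraction at the allylic positions of 20 may compete, or the acceptor may oligomerise. Fallback (ionic chemistry), setting out from 20: DBU-mediated Michael addition of nitromethane, with kinetic convex-face protonation of the lactone enolate, gives the 3-(2-nitroethyl) lactone F10; a titanium(III)-mediated Nef reaction (TiCl3, NH4OAc buffer, THF/H2O) converts CH2NO2 into CHO and returns to the route at 22.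

Further compounds
F1 | step 13 | (3S,3aR,5S,6S,7aR)-6-ethenyl-3-(2-hydroxyethyl)-6-methyl-5-(prop-1-en-2-yl)hexahydro-1-benzofuran-2(3H)-one | OCC[C@@H]1C(=O)O[C@@H]2C[C@@](C)(C=C)[C@H](C(=C)C)C[C@H]12
F2 | step 13 | (3S,3aR,5S,6S,7aR)-6-ethenyl-3-(2-iodoethyl)-6-methyl-5-(prop-1-en-2-yl)hexahydro-1-benzofuran-2(3H)-one | ICC[C@@H]1C(=O)O[C@@H]2C[C@@](C)(C=C)[C@H](C(=C)C)C[C@H]12
F3 | step 13 | {2-[(3S,3aR,5S,6S,7aR)-6-ethenyl-6-methyl-2-oxo-5-(prop-1-en-2-yl)octahydro-1-benzofuran-3-yl]ethyl}zinc iodide | I[Zn]CC[C@@H]1C(=O)O[C@@H]2C[C@@](C)(C=C)[C@H](C(=C)C)C[C@H]12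
F4 | step 13 | (5R,6R)-3-bromo-6-ethenyl-6-methyl-5-(prop-1-en-2-yl)-4,5,6,7-tetrahydro-1-benzofuran-2(3H)-one (either C3 epimer, C3 left undefined) | C=C[C@@]1(C)CC2=C(C(Br)C(=O)O2)C[C@@H]1C(=C)C
F5 | step 13 | (5R,6R,7aR)-3-bromo-6-ethenyl-6-methyl-5-(prop-1-en-2-yl)-5,6,7,7a-tetrahydro-1-benzofuran-2(4H)-one | C=C[C@@]1(C)C[C@H]2OC(=O)C(Br)=C2C[C@@H]1C(=C)C
F6 | step 2 | {[(4S,5R)-5-ethenyl-4-(2-iodopropan-2-yl)-5-methylcyclohex-1-en-1-yl]oxy}trimethylsilane | C=C[C@@]1(C)CC(O[Si](C)(C)C)=CC[C@@H]1C(C)(C)I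
F7 | step 2 | {[(4R,5R)-5-ethenyl-5-methyl-4-(prop-1-en-2-yl)cyclohex-1-en-1-yl]oxy}trimethylsilane | C=C[C@@]1(C)CC(O[Si](C)(C)C)=CC[C@@H]1C(=C)C
F8 | step 7 | {[(4R,5S)-5-ethenyl-4-(2-iodopropan-2-yl)-5-methylcyclohex-1-en-1-yl]oxy}trimethylsilane | C=C[C@]1(C)CC(O[Si](C)(C)C)=CC[C@H]1C(C)(C)I
F9 | step 7 | {[(4S,5S)-5-ethenyl-5-methyl-4-(prop-1-en-2-yl)cyclohex-1-en-1-yl]oxy}trimethylsilane | C=C[C@]1(C)CC(O[Si](C)(C)C)=CC[C@H]1C(=C)C
F10 | step 11 | (3S,3aR,5S,6S,7aR)-6-ethenyl-6-methyl-3-(2-nitroethyl)-5-(prop-1-en-2-yl)hexahydro-1-benzofuran-2(3H)-one | O=[N+]([O-])CC[C@@H]1C(=O)O[C@@H]2C[C@@](C)(C=C)[C@H](C(=C)C)C[C@H]12
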